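**Retrosynthetic overview**
1. The biaryl bond is made last but one: Suzuki union of oxolane bromide 12 (borylated in the flask) with tetralin bromide 13, then global debenzylation.
2. Tetralin 13 comes from oxolane 12 itself, by acid ionisation of the benzylic C–O bond and Friedel–Crafts closure, so one monomer serves both halves.
3. Oxolane 12 comes from hydroxy-lactone 10 (C=O to CH2), and 10 from cis-lactone 6 by enolate benzylation, then enolate hydroxylation anti to the two cis groups.
4. Key C–C bond (C7–C8, lignan numbering): lactone 6 from aryl aldehyde 2 and enal 5 by an enantioselective NHC homoenolate annulation, in which the enal β-carbon attacks the aldehyde carbon as a nucleophile.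
5. Ring order: five-membered lactone (later the oxolane) first, tetralin second on part of the material, biaryl bond third.

Assumption: the SMILES is taken literally (oxolane half 7R,8R,8'S with aryl, CH2OH and benzyl all on one face; tetralin half 2S,3S,4S), and the enantiomer of the triazolium salt of step 3 that gives the (4R,5R)-lactone is assigned by a test reaction.

**Step 1**
Reactants: 1 5-bromovanillin (3-bromo-4-hydroxy-5-methoxybenzaldehyde)
Product: 2 4-(benzyloxy)-3-bromo-5-methoxybenzaldehyde
Conditions: BnBr (1.2 equiv), K2CO3 (1.5 equiv), DMF, 60 °C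
Reagents that add atoms: benzyl bromide, BrCc1ccccc1
Why: Williamson ether synthesis; the benzyl ether prevents phenoxide formation (which would deactivate the aldehyde in step 3) and survives every later step until hydrogenolysis.

**Step 2**
Reactants: 3 allyl benzyl ether; 4 (E)-crotonaldehyde
Product: 5 (E)-4-(benzyloxy)but-2-enal
Conditions: 4 (3 equiv), second-generation Hoveyda–Grubbs catalyst RuCl2(H2IMes)(=CH-C6H4-2-OiPr) (2 mol %), CH2Cl2, 40 °C
Reagents that add atoms: none
Why: Olefin cross-metathesis of a terminal allyl ether with an enal partner, driven by loss of propene and E-selective under thermodynamic control.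

**Step 3 (key step)**
Reactants: 2 4-(benzyloxy)-3-bromo-5-methoxybenzaldehyde; 5 (E)-4-(benzyloxy)but-2-enal
Product: 6 (4R,5R)-4-[(benzyloxy)methyl]-5-[4-(benzyloxy)-3-bromo-5-methoxyphenyl]oxolan-2-one
Conditions: 2 (1.0 equiv), 5 (1.5 equiv, added over 8 h), cis-2-mesityl-5a,10b-dihydro-4H,6H-indeno[2,1-b][1,2,4]triazolo[4,3-d][1,4]oxazin-2-ium chloride (10 mol %, single enantiomer selected for (4R,5R)-6), DBU (10 mol %), LiCl (1.0 equiv), 4 Å MS, THF, 23 °C; chromatography to remove the minor trans-lactone, one recrystallisation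
Reagents that add atoms: none
Why: Proposed new method: an enantioselective NHC-catalysed homoenolate [3+2] annulation in which the triazolylidene adds to enal 5 to give the extended Breslow intermediate, its C3 (the normally electrophilic β-carbon) attacks the Li+-activated carbonyl carbon of 2, and the new alkoxide acylates the acyl azolium to close the lactone and release the carbene; the closed Li-bridged transition state places aryl and CH2OBn cis, as in the closest known reaction type (the racemic imidazolylidene-catalysed enal plus aryl aldehyde γ-butyrolactone annulation), while the aminoindanol backbone blocks one face of the homoenolate so that C4 and C5 are set together as 4R,5R, as in the known highly enantioselective triazolium homoenolate annulations of isatins and nitroalkenes.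

**Step 4**
Reactants: 7 4-(benzyloxy)-3-methoxybenzyl alcohol
Product: 8 4-(benzyloxy)-3-methoxybenzyl bromide
Conditions: PBr3 (0.4 equiv), Et2O, 0 °C; used fresh
Reagents that add atoms: phosphorus tribromide, BrP(Br)Br
Why: PBr3 bromination: SN2 displacement by bromide on the phosphite ester of a primary benzylic alcohol.

**Step 5**
Reactants: 6 the cis-lactone; 8 4-(benzyloxy)-3-methoxybenzyl bromide
Product: 9 (3S,4R,5R)-3-[4-(benzyloxy)-3-methoxybenzyl]-4-[(benzyloxy)methyl]-5-[4-(benzyloxy)-3-bromo-5-methoxyphenyl]oxolan-2-one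
Conditions: LiN(SiMe3)2 (1.1 equiv), THF, −78 °C; then 8 (1.2 equiv), −78 → −30 °C
Reagents that add atoms: none
Why: Lactone enolate alkylation with a reactive benzylic bromide; attack anti to the C4 substituent gives the 3,4-trans product, but the C3 configuration is erased in step 6 and does not matter.

**Step 6**
Reactants: 9 the 3-benzyl lactone
Product: 10 (3S,4R,5R)-3-[4-(benzyloxy)-3-methoxybenzyl]-4-[(benzyloxy)methyl]-5-[4-(benzyloxy)-3-bromo-5-methoxyphenyl]-3-hydroxyoxolan-2-one
Conditions: KN(SiMe3)2 (1.3 equiv), THF, −78 → −40 °C; then 2-(benzenesulfonyl)-3-phenyloxaziridine (1.5 equiv), −78 °C; AcOH quench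
Reagents that add atoms: 2-(benzenesulfonyl)-3-phenyloxaziridine (Davis oxaziridine), O=S(=O)(c1ccccc1)N1OC1c1ccccc1
Why: Davis enolate hydroxylation; the planar enolate is oxidised on the face anti to the cis C4-CH2OBn and C5-aryl groups, so OH enters trans to both and the benzyl group ends cis to them, which sets the tertiary carbinol as 3S.

**Step 7**
Reactants: 10 the hydroxy-lactone
Product: 12 (3S,4R,5R)-3-[4-(benzyloxy)-3-methoxybenzyl]-4-[(benzyloxy)methyl]-5-[4-(benzyloxy)-3-bromo-5-methoxyphenyl]oxolan-3-ol, via lactol 11 (not isolated)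
Conditions: i-Bu2AlH (2.2 equiv), CH2Cl2, −78 °C; then Et3SiH (5 equiv), BF3·OEt2 (4 equiv), −78 → −50 °C; aq. KNaC4H4O6 work-up
Reagents that add atoms: none
Why: Partial lactone reduction followed by ionic hydrogenation of the lactol through its oxocarbenium ion; no stereocentre is touched, and at −78 °C the lactol ionises far faster than the benzylic C5–O bond, so the 4,5-cis relationship is kept.

**Step 8**
Reactants: 12 the oxolane bromide (about half of the material)
Product: 13 (2S,3S,4S)-6-(benzyloxy)-3-[(benzyloxy)methyl]-4-[4-(benzyloxy)-3-bromo-5-methoxyphenyl]-2-(hydroxymethyl)-7-methoxy-1,2,3,4-tetrahydronaphthalen-2-ol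
Conditions: CF3CO2H (10 equiv), CH2Cl2, 0 °C → rt
Reagents that add atoms: none
Why: Acid ionisation of the p-alkoxybenzylic C5–O bond and intramolecular Friedel–Crafts alkylation para to the methoxy group of the benzyl ring (the olivil to cycloolivil type rearrangement); the aryl group takes the equatorial position trans to the neighbouring CH2OBn (new centre 4S), the other two centres are untouched, and any re-closed oxolane simply re-ionises until the irreversible C–C bond forms.

**Step 9**
Reactants: 12 the oxolane bromide; 13 the tetralin bromide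
Product: 15 (2S,3S,4S)-6-(benzyloxy)-4-{2,2'-bis(benzyloxy)-5'-[(2R,3R,4S)-4-[4-(benzyloxy)-3-methoxybenzyl]-3-[(benzyloxy)methyl]-4-hydroxyoxolan-2-yl]-3,3'-dimethoxybiphenyl-5-yl}-3-[(benzyloxy)methyl]-2-(hydroxymethyl)-7-methoxy-1,2,3,4-tetrahydronaphthalen-2-ol, via pinacol boronate 14 (not isolated)
Conditions: 12 (1.1 equiv), bis(pinacolato)diboron (1.15 equiv), Pd2(dba)3 (2 mol %), XPhos (8 mol %), KOAc (3 equiv), 1,4-dioxane, 100 °C; then 13 (1.0 equiv), aq. K3PO4 (3 equiv), 100 °C
Reagents that add atoms: bis(pinacolato)diboron, CC1(C)OB(OC1(C)C)B1OC(C)(C)C(C)(C)O1 (supplies the Bpin group of 14; no boron remains in 15)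
Why: One-pot Miyaura borylation then Suzuki–Miyaura coupling; zerovalent palladium with a bulky biarylphosphine inserts into both electron-rich ortho-alkoxy aryl bromides, tolerates the free alcohols, and forms a biaryl with only two ortho substituents, so no stereocentre and no stable axis is involved.

**Step 10**
Reactants: 15 the hexa-O-benzyl dimer
Product: 16 (2S,3S,4S)-4-{2,2'-dihydroxy-5'-[(2R,3R,4S)-4-hydroxy-4-(4-hydroxy-3-methoxybenzyl)-3-(hydroxymethyl)oxolan-2-yl]-3,3'-dimethoxybiphenyl-5-yl}-2,3-bis(hydroxymethyl)-7-methoxy-1,2,3,4-tetrahydronaphthalene-2,6-diol (target CNP0344108.1)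
Conditions: H2 (1 atm), 10% Pd/C, EtOAc–EtOH 1:1, rt, monitored
Reagents that add atoms: none
Why: Catalytic hydrogenolysis of four aryl and two primary alkyl benzyl ethers under neutral conditions, where the hindered 2-aryl-oxolane C–O bond and the tetralin benzylic positions react much more slowly, so all six stereocentres are preserved.

**Compound list**
1 | 5-bromovanillin | COc1cc(C=O)cc(Br)c1O | starting material
2 | 4-(benzyloxy)-3-bromo-5-methoxybenzaldehyde | COc1cc(C=O)cc(Br)c1OCc1ccccc1 | intermediate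
3 | allyl benzyl ether | C=CCOCc1ccccc1 | starting material
4 | (E)-crotonaldehyde | C/C=C/C=O | starting material
5 | (E)-4-(benzyloxy)but-2-enal | O=C/C=C/COCc1ccccc1 | intermediate
6 | (4R,5R)-4-[(benzyloxy)methyl]-5-[4-(benzyloxy)-3-bromo-5-methoxyphenyl]oxolan-2-one (4,5-cis) | C1C(=O)O[C@@H](c2cc(OC)c(OCc3ccccc3)c(Br)c2)[C@H]1COCc1ccccc1 | intermediate
7 | 4-(benzyloxy)-3-methoxybenzyl alcohol | COc1cc(CO)ccc1OCc1ccccc1 | starting material
8 | 4-(benzyloxy)-3-methoxybenzyl bromide | COc1cc(CBr)ccc1OCc1ccccc1 | intermediate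
9 | (3S,4R,5R)-3-[4-(benzyloxy)-3-methoxybenzyl]-4-[(benzyloxy)methyl]-5-[4-(benzyloxy)-3-bromo-5-methoxyphenyl]oxolan-2-one (3,4-trans, 4,5-cis) | COc1cc(C[C@@H]2C(=O)O[C@@H](c3cc(OC)c(OCc4ccccc4)c(Br)c3)[C@H]2COCc2ccccc2)ccc1OCc1ccccc1 | intermediate
10 | (3S,4R,5R)-3-[4-(benzyloxy)-3-methoxybenzyl]-4-[(benzyloxy)methyl]-5-[4-(benzyloxy)-3-bromo-5-methoxyphenyl]-3-hydroxyoxolan-2-one (benzyl, CH2OBn and aryl cis; OH trans) | COc1cc(C[C@@]2(O)C(=O)O[C@@H](c3cc(OC)c(OCc4ccccc4)c(Br)c3)[C@H]2COCc2ccccc2)ccc1OCc1ccccc1 | intermediate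
11 | (3S,4R,5R)-3-[4-(benzyloxy)-3-methoxybenzyl]-4-[(benzyloxy)methyl]-5-[4-(benzyloxy)-3-bromo-5-methoxyphenyl]oxolane-2,3-diol (lactol, both C2 epimers, held as its aluminium alkoxide in the flask of step 7) | COc1cc(C[C@@]2(O)C(O)O[C@@H](c3cc(OC)c(OCc4ccccc4)c(Br)c3)[C@H]2COCc2ccccc2)ccc1OCc1ccccc1 | intermediate
12 | (3S,4R,5R)-3-[4-(benzyloxy)-3-methoxybenzyl]-4-[(benzyloxy)methyl]-5-[4-(benzyloxy)-3-bromo-5-methoxyphenyl]oxolan-3-ol | COc1cc(C[C@@]2(O)CO[C@@H](c3cc(OC)c(OCc4ccccc4)c(Br)c3)[C@H]2COCc2ccccc2)ccc1OCc1ccccc1 | intermediate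
13 | (2S,3S,4S)-6-(benzyloxy)-3-[(benzyloxy)methyl]-4-[4-(benzyloxy)-3-bromo-5-methoxyphenyl]-2-(hydroxymethyl)-7-methoxy-1,2,3,4-tetrahydronaphthalen-2-ol | COc1cc(cc(Br)c1OCc1ccccc1)[C@H]1c2cc(OCc3ccccc3)c(OC)cc2C[C@@](O)(CO)[C@@H]1COCc1ccccc1 | intermediate
14 | (3S,4R,5R)-3-[4-(benzyloxy)-3-methoxybenzyl]-4-[(benzyloxy)methyl]-5-[4-(benzyloxy)-3-methoxy-5-(4,4,5,5-tetramethyl-1,3,2-dioxaborolan-2-yl)phenyl]oxolan-3-ol (formed in the flask of step 9) | COc1cc(C[C@@]2(O)CO[C@@H](c3cc(OC)c(OCc4ccccc4)c(B4OC(C)(C)C(C)(C)O4)c3)[C@H]2COCc2ccccc2)ccc1OCc1ccccc1 | intermediate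
15 | hexa-O-benzyl ether of the target (name as in step 9) | COc1cc(C[C@@]2(O)CO[C@@H](c3cc(OC)c(OCc7ccccc7)c(-c4cc([C@H]5c6cc(OCc7ccccc7)c(OC)cc6C[C@@](O)(CO)[C@@H]5COCc5ccccc5)cc(OC)c4OCc4ccccc4)c3)[C@H]2COCc2ccccc2)ccc1OCc1ccccc1 | intermediate
16 | target CNP0344108.1 (name as in step 10) | COc1cc(C[C@@]2(O)CO[C@@H](c3cc(OC)c(O)c(-c4cc([C@H]5c6cc(O)c(OC)cc6C[C@@](O)(CO)[C@@H]5CO)cc(OC)c4O)c3)[C@H]2CO)ccc1O | target

**Totals**
Total steps: 10. Longest linear sequence: 8 steps (1, 3, 5, 6, 7, 8, 9, 10).

**Three steps most likely to fail**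

Step 3 is the riskiest. The enantioselective annulation with an aryl aldehyde partner is unproven, the cis:trans ratio may be only about 4:1, the enal can annulate with itself, and benzyloxide may be lost from the homoenolate. Fallback: starting from 2 and 5, the annulation is run with achiral 1,3-dimesitylimidazolium chloride and DBU, the established racemic protocol. This gives the racemic cis-lactone, that is 6 together with its mirror image, the (4S,5S)-lactone F1. The two are separated by preparative chiral SFC, so the absolute configuration comes from resolution instead of catalyst control, and the route is rejoined at 6.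

Step 8 is the second risk. The 3-bromo-4-benzyloxy aryl group ionises sluggishly, and the tertiary alcohol may dehydrate or a benzyl ether may be lost before ring closure. Fallback: starting from lactone 10, CF3CO2H ionises the benzylic lactone C–O bond, with the carboxylic acid as a poorly returning leaving group. Friedel–Crafts closure then gives the tetralin hydroxy acid F4, and BH3·SMe2 reduces its carboxyl group to CH2OH, which rejoins the route at 13.

Step 7 is the third risk. BF3 could ionise the benzylic C5–O bond (epimerisation to the 4,5-trans oxolane or over-reduction), or the α-hydroxy oxocarbenium ion could undergo a 1,2-shift. Fallback: starting from 10, LiBH4 in THF–MeOH opens the lactone to the butane-1,2,4-triol F2. Bu2SnO-catalysed tosylation (TsCl, Et3N) then selects the primary hydroxyl of its 1,2-diol to give the primary tosylate F3. NaH in THF closes the ring by intramolecular Williamson etherification at the CH2 carbon, directly or through the terminal epoxide, with retention at all three stereocentres, and the route is rejoined at 12.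

**Further compounds**
F1 | step 3 | (4S,5S)-4-[(benzyloxy)methyl]-5-[4-(benzyloxy)-3-bromo-5-methoxyphenyl]oxolan-2-one | C1C(=O)O[C@H](c2cc(OC)c(OCc3ccccc3)c(Br)c2)[C@@H]1COCc1ccccc1
F2 | step 7 | (2S,3R,4R)-2-[4-(benzyloxy)-3-methoxybenzyl]-3-[(benzyloxy)methyl]-4-[4-(benzyloxy)-3-bromo-5-methoxyphenyl]butane-1,2,4-triol | COc1cc(C[C@@]([C@H](COCc2ccccc2)[C@@H](O)c2cc(OC)c(OCc3ccccc3)c(Br)c2)(O)CO)ccc1OCc1ccccc1
F3 | step 7 | (2S,3R,4R)-2-[4-(benzyloxy)-3-methoxybenzyl]-3-[(benzyloxy)methyl]-4-[4-(benzyloxy)-3-bromo-5-methoxyphenyl]-2,4-dihydroxybutyl 4-methylbenzenesulfonate | COc1cc(C[C@@]([C@H](COCc2ccccc2)[C@@H](O)c2cc(OC)c(OCc3ccccc3)c(Br)c2)(O)COS(=O)(=O)c2ccc(C)cc2)ccc1OCc1ccccc1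
F4 | step 8 | (2S,3S,4S)-6-(benzyloxy)-3-[(benzyloxy)methyl]-4-[4-(benzyloxy)-3-bromo-5-methoxyphenyl]-2-hydroxy-7-methoxy-1,2,3,4-tetrahydronaphthalene-2-carboxylic acid | COc1cc(cc(Br)c1OCc1ccccc1)[C@H]1c2cc(OCc3ccccc3)c(OC)cc2C[C@@](O)(C(O)=O)[C@@H]1COCc1ccccc1
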